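## The problem

The target is a pterocarpan. A chroman (rings A and B) and a 2,3-dihydrobenzofuran (rings C and D) share the C6a–C11a bond, and a fifth ring, a 2,2-dimethyl-3,4-dihydro-2H-pyran (ring E), is fused across C1–C2 of ring A with its oxygen on C1. Ring A is therefore a fully differentiated phloroglucinol: O1 lies in ring E, O3 is a free phenol, O5 lies in ring B, C2 carries the former prenyl carbon and only C4 bears hydrogen. Which oxygen ends up where must be settled early, because it cannot be corrected once the rings are closed. The only stereocentres are C6a and C11a, both S and cis. A trans B/C fusion is badly strained, so either centre dictates the other once ring C exists, or both can be set together by a syn addition across C6a=C11a; the real task is absolute configuration. The benzylic aryl ether C11a–O11 sits ortho and para to three ring A oxygens and ionises easily in acid, so the closing steps must be mild and the C3 phenol needs a protecting group that leaves without acid. Ring D is bonded to two neighbouring atoms, C6a (through C6b) and O11 (through C10a), which are the α-carbon and the carbonyl oxygen of the ring A/B chroman-4-one. A 1,2-dihaloanisole can therefore be laid across that enolate in one operation, and the methoxy group (para to C6b, meta to C10a) is matched by an iodide para and a bromide meta to it.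

## Retrosynthesis

**13 ⇒ 12.** The O–Si bond at C3 is cut. A triisopropylsilyl ether is chosen because buffered fluoride removes it without touching the acid-labile C11a–O11 bond, and because it is bulky enough to survive carbonate, hydride and mild acid earlier on. The forward step only has to be non-acidic.

**12 ⇒ 11.** The two C–H bonds at C6a and C11a are removed, giving the flat, achiral pterocarpene 11. This erases both stereocentres at once and exposes a benzofuran, which is what the ring D annulation delivers. The neighbouring cut, C11a–O11 back to an isoflavanol, is the classical one but would give up that annulation. The forward reaction is a face-selective syn hydrogenation of a tetrasubstituted benzofuran bond. This is the demanding step of the plan, and it is kept on the silyl ether for solubility in hexane.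

**11 ⇒ 8 + 9.** Both bonds to ring D, C6a–C6b and O11–C10a, are cut, leading to chromanone 8 and 2-bromo-1-iodo-4-methoxybenzene 9. Cutting only one of them would require a protected ring D phenol and a separate ring closure. Here the precursor loses one ring and one arene, and 9 is commercial. The forward reaction must engage C–I before C–Br and must spare the base-sensitive chromanone.

**8 ⇒ 7.** The C8–C9 single bond of the pyranone ring (tricycle numbering) is traced back to the double bond of chromone 7. The chromone is what a one-carbon homologation of an ortho-hydroxyacetophenone delivers directly, so one conjugate reduction is the price. It must stop at the ketone.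

**7 ⇒ 5 (through 6).** The O–C and C–C bonds of the single carbon between the phenol oxygen and the acetyl methyl are cut, and that carbon comes from dimethylformamide dimethyl acetal. A Friedel–Crafts closure of an aryloxypropionic acid would face an ortho/ortho regiochemical choice. Here the acetyl group already marks the position, and only one hydroxyl of 5 is free.

**5 ⇒ 4.** The O–C(CH3)2 bond of ring E is cut, giving the ortho-prenylphenol 4. The prenyl group of 4 has a free hydroxyl on one side and a silyl ether on the other, so acid closure can only place the ring oxygen at the future C1.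

**4 ⇒ 3.** The O–Si bond is cut. The forward silylation must pick the para hydroxyl of 3, which is the most acidic and the only one not engaged with the acetyl group. Silylation is placed after prenylation because the C-alkylation runs in aqueous alkali, which an aryl silyl ether would not survive.

**3 ⇒ 1 + 2.** The aryl–CH2 bond is cut, giving 2,4,6-trihydroxyacetophenone 1 and prenyl bromide 2. The two open ring positions of 1 are equivalent, so only C- versus O-alkylation and mono- versus bis-alkylation are at issue.

## Roads not taken

**Alternative 1:** The cut goes through C11a–C11b and O11–C11a and leads to the open-chain (S)-aldehyde A1, a 2-aryl-3-aryloxypropanal with a MOM-protected ring D phenol and a symmetric 3,5-bis(allyloxy)phenyl ether as ring A.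
- Forward step: acid with a thiol scavenger would free the phenol, ring A would add to the aldehyde (ring B), and the benzylic cation would be caught by the phenol (ring C) to give the cis-pterocarpan A2.
- Merits: two rings close in one metal-free step, the symmetric ring A makes the Friedel–Crafts event regiochemically trivial, and the cis fusion is automatic. In rings formed per step this road is better than the chosen one, and it has no alkene to hydrogenate.
- Weak points: C6a of A1 is the benzylic α-carbon of an aldehyde and can enolise under the acid that triggers the cascade, so its configuration is not secure. A2 also lacks ring E. Its two allyl ethers at O1 and O3 would have to be told apart, C2 prenylated, and the pyran closed onto O1 rather than O3, on a pterocarpan whose C11a–O11 bond does not tolerate the acid that chroman formation needs.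
- Comparison: the chosen plan differentiates all three ring A oxygens and closes ring E on the robust acetophenones 4 and 5, and needs only two steps after its key step.

**Alternative 2:** The cut goes through C4a–O5 and C11b–C11a and leads to the ortho-silylaryl triflate A3 (ring A with ring E and a benzyl ether) and the 2-arylacrolein A4.
- Forward step: CsF would release the aryne from A3, the aldehyde of A4 would add across it, and the ortho-quinone methide formed would close by oxa-6π electrocyclisation to the isoflav-3-ene A5.
- Merits: it is the most convergent of the four plans, and the C1 alkoxy group of the aryne should direct the carbonyl oxygen to C4a. The trisubstituted alkene of A5 is a better-precedented substrate for enantioselective hydrogenation than the tetrasubstituted benzofuran bond of 11. On that point this road is ahead.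
- Weak points: A3 is a pentasubstituted benzene with silyl and triflate groups to be placed ortho to each other in a defined sense, which would take more steps than the whole sequence to 8. A5 has no stereocentre and no O11–C11a bond, so an enantioselective reduction, two debenzylations and an oxidative benzylic C–O closure on a very electron-rich ring would still follow.
- Comparison: the chosen plan has both ring D bonds in place after the key step, two steps left instead of at least three, and far cheaper building blocks.

**Alternative 3:** The cut goes through C6a–C11a and leads to the ring D aryldiazoacetate A6, whose O11 carries the ring A benzyl group.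
- Forward step: with a chiral dirhodium tetracarboxylate such as Rh2(PTTL)4 (the enantiomer that furnishes the (2S,3R) product), the carbenoid carbon would insert into the benzylic C–H bond (a 1,5-insertion) to give the cis-2,3-dihydrobenzofuran ester A7 with both stereocentres set.
- Merits: both centres are formed in one catalytic step of a reaction class with a good record for cis-2-aryl-2,3-dihydrobenzofuran-3-carboxylates. In absolute stereocontrol this road is clearly stronger than the chosen plan, whose hydrogenation is unproven.
- Weak points: the benzylic CH2 of A6 is flanked by two ortho oxygen substituents, and the ether oxygen can intercept the carbenoid as an oxonium ylide. The cis ester of A7 can epimerise to the trans isomer, which cannot close ring B. A6 needs a ring A benzylic alcohol that already carries ring E and two distinguishable silyl ethers. After the key step, ester reduction, selective desilylation at O5, a Mitsunobu closure of O5–C6 and a final desilylation remain.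
- Comparison: the chosen plan is shorter (eight steps in all) and has a precedented transfer-hydrogenation detour from 8 (see the fallback to step 7) should its stereo-defining step fail.

Key step: step 6

Assumption: the sense of induction of the ruthenium–carbene catalyst on this tetrasubstituted benzofuran cannot be derived safely from the 2-substituted cases. Step 7 is written with the (R,R) ligand, and the equally available (S,S) antipode is to be used if that is the one that delivers hydrogen to the face giving (6aS,11aS).

Step 1
Reactants: 1 2,4,6-trihydroxyacetophenone; 2 prenyl bromide (1-bromo-3-methylbut-2-ene)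
Product: 3 1-[2,4,6-trihydroxy-3-(3-methylbut-2-en-1-yl)phenyl]ethanone
Conditions: 2 (0.9 equiv), 10% aq KOH, 0 °C to rt
Reagents that add atoms: none
Why: C-alkylation of an ambident phloroglucinol phenolate; in water the phenolate oxygens are hydrogen-bonded and the soft allylic bromide is taken up at the ring carbon, the two open positions of 1 are equivalent, and a deficit of 2 limits bis-prenylation.

Step 2
Reactants: 3 1-[2,4,6-trihydroxy-3-(3-methylbut-2-en-1-yl)phenyl]ethanone
Product: 4 1-[2,6-dihydroxy-3-(3-methylbut-2-en-1-yl)-4-(triisopropylsilyloxy)phenyl]ethanone
Conditions: TIPSCl (1.05 equiv), imidazole, CH2Cl2, 0 °C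
Reagents that add atoms: triisopropylsilyl chloride, CC(C)[Si](Cl)(C(C)C)C(C)C
Why: Regioselective O-silylation; the hydroxyl para to the acetyl group is the most acidic and is not tied to the carbonyl, whereas both ortho hydroxyls are chelated or crowded by the acetyl group, and the bulky silyl chloride amplifies that difference.

Step 3
Reactants: 4 1-[2,6-dihydroxy-3-(3-methylbut-2-en-1-yl)-4-(triisopropylsilyloxy)phenyl]ethanone
Product: 5 1-[7-hydroxy-2,2-dimethyl-5-(triisopropylsilyloxy)chroman-8-yl]ethanone
Conditions: Amberlyst 15 (sulfonic acid resin), toluene, 50 °C
Reagents that add atoms: none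
Why: Acid-catalysed Markovnikov hydroalkoxylation of an ortho-prenylphenol (6-endo closure onto the tertiary cation); the only free hydroxyl next to the prenyl group is the one between it and the acetyl group, so the ring E oxygen is fixed at the future C1, and an aryl triisopropylsilyl ether tolerates a dry sulfonic acid resin.

Step 4
Reactants: 5 1-[7-hydroxy-2,2-dimethyl-5-(triisopropylsilyloxy)chroman-8-yl]ethanone
Product: 7 2,2-dimethyl-5-(triisopropylsilyloxy)-3,4-dihydro-2H,10H-pyrano[2,3-f]chromen-10-one (the chromone), via enaminone 6 (not isolated)
Conditions: Me2NCH(OMe)2 (3 equiv), toluene, 90 °C; evaporate; then 2 M HCl, CH2Cl2, rt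
Reagents that add atoms: N,N-dimethylformamide dimethyl acetal, COC(OC)N(C)C
Why: Enaminone chromone synthesis; the acetal condenses with the methyl ketone to the (E)-enaminone 6, and acid lets the single free phenol add to the β-carbon and expel dimethylamine, a closure that is unambiguous because 5 has only one hydroxyl.

Step 5
Reactants: 7 2,2-dimethyl-5-(triisopropylsilyloxy)-3,4-dihydro-2H,10H-pyrano[2,3-f]chromen-10-one
Product: 8 2,2-dimethyl-5-(triisopropylsilyloxy)-3,4,8,9-tetrahydro-2H,10H-pyrano[2,3-f]chromen-10-one (the chroman-4-one; ring oxygen of the dimethylpyran on the carbon peri to the carbonyl)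
Conditions: LiBH(s-Bu)3 (1.1 equiv), THF, −78 °C; then H2O
Reagents that add atoms: none
Why: Conjugate (1,4) hydride reduction of a chromone by a bulky trialkylborohydride; the carbonyl is a vinylogous ester shielded by the peri alkoxy group, so hydride adds at the unsubstituted β-carbon and the lithium enolate is simply protonated on quenching at low temperature.

Step 6
Reactants: 8 2,2-dimethyl-5-(triisopropylsilyloxy)-3,4,8,9-tetrahydro-2H,10H-pyrano[2,3-f]chromen-10-one; 9 2-bromo-1-iodo-4-methoxybenzene
Product: 11 9-methoxy-3-(triisopropylsilyloxy)-6a,11a-didehydropterocarpan bearing the 2,2-dimethyl-3,4-dihydro-2H-pyran ring E across C1–C2 (oxygen on C1) (the pterocarpene), via bromoaryl ketone 10 (not isolated)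
Conditions: Pd2(dba)3 (2.5 mol%), bis[2-(diphenylphosphino)phenyl] ether (DPEphos, 6 mol%), Cs2CO3 (3 equiv), 9 (1.1 equiv), toluene, 100 °C
Reagents that add atoms: none
Why: Zerovalent palladium inserts into the C–I bond of 9 well before the C–Br bond, the caesium enolate of 8 (only the CH2 next to the carbonyl, the future C6a, can enolise) displaces iodide on the arylpalladium iodide, and C–C reductive elimination gives 10 with the carbon para to methoxy on C6a. Ketone 10 is more acidic than 8 and enolises again; oxidative addition into the now neighbouring C–Br bond and binding of the enolate oxygen give a six-membered oxapalladacycle, from which C–O reductive elimination closes ring C. The closest known reaction type is the palladium-catalysed one-pot α-arylation and intramolecular O-arylation of ketones with 1,2-dihaloarenes to give benzofurans. Ring C, five-membered, is thus closed by reductive elimination inside a palladacycle and not by an exo or endo nucleophilic attack, and aromatisation to the furan makes the closure irreversible. No stereocentre is formed, since C6a of racemic 10 becomes trigonal. Three selectivities are needed: the orientation of ring D, secured by the reactivity gap between C–I and C–Br; mono- over diarylation, secured because the intramolecular O-arylation of 10 outruns a second intermolecular coupling at its hindered tertiary α-carbon; and survival of the chromanone and the silyl ether, secured by the weak, heterogeneous base Cs2CO3 in toluene, under which any retro-oxa-Michael opening is reversible. The wide bite angle of DPEphos is what favours the difficult C–O reductive elimination.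

Step 7
Reactants: 11 9-methoxy-3-(triisopropylsilyloxy)-6a,11a-didehydropterocarpan with ring E across C1–C2
Product: 12 (6aS,11aS)-9-methoxy-3-(triisopropylsilyloxy)pterocarpan with the 2,2-dimethyl-3,4-dihydro-2H-pyran ring E across C1–C2 (oxygen on C1), cis-fused
Conditions: Ru(cod)(2-methylallyl)2 (5 mol%), (R,R)-SINpEt·HBF4 (1,3-bis[(1R)-1-(naphthalen-1-yl)ethyl]-4,5-dihydroimidazolium tetrafluoroborate, 10 mol%), KOtBu (15 mol%), n-hexane, 70 °C; then 11, H2 (100 bar), 40 °C
Reagents that add atoms: none
Why: Proposed new method: the closest known reaction type is the ruthenium N-heterocyclic carbene catalysed enantioselective hydrogenation of 2- and 3-substituted benzofurans to 2,3-dihydrobenzofurans, which has not been shown for a tetrasubstituted 2-aryl-3-alkyl benzofuran bond held in a pyran ring; the reasoning is that the same ruthenium hydride should bind the electron-rich furan π-bond on one face of the flat benzofuro[3,2-c]chromene, both faces of which are open, and transfer both hydrogens syn, so that C6a and C11a are set together as the cis pair while the C2-symmetric naphthylethyl pocket of the carbene chooses the face, the benzene rings and aryl–oxygen bonds staying intact.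

Step 8
Reactants: 12 (6aS,11aS)-9-methoxy-3-(triisopropylsilyloxy)pterocarpan with ring E across C1–C2
Product: 13 (6aS,11aS)-3-hydroxy-9-methoxypterocarpan with the 2,2-dimethyl-3,4-dihydro-2H-pyran ring E across C1–C2 (oxygen on C1), the target CNP0207547.1
Conditions: Bu4NF (1.2 equiv), AcOH (1.2 equiv), THF, 0 °C
Reagents that add atoms: none
Why: Fluoride-induced cleavage of an aryl silyl ether; buffering with acetic acid keeps the electron-rich phenoxide from building up, and neither stereocentre nor the benzylic C11a–O11 bond is involved.

## Compound list

1 | 2,4,6-trihydroxyacetophenone | CC(=O)c1c(O)cc(O)cc1O | starting material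
2 | prenyl bromide (1-bromo-3-methylbut-2-ene) | CC(C)=CCBr | starting material
3 | 1-[2,4,6-trihydroxy-3-(3-methylbut-2-en-1-yl)phenyl]ethanone | CC(=O)c1c(O)cc(O)c(CC=C(C)C)c1O | intermediate
4 | 1-[2,6-dihydroxy-3-(3-methylbut-2-en-1-yl)-4-(triisopropylsilyloxy)phenyl]ethanone | CC(=O)c1c(O)cc(O[Si](C(C)C)(C(C)C)C(C)C)c(CC=C(C)C)c1O | intermediate
5 | 1-[7-hydroxy-2,2-dimethyl-5-(triisopropylsilyloxy)chroman-8-yl]ethanone | CC(=O)c1c(O)cc(O[Si](C(C)C)(C(C)C)C(C)C)c2CCC(C)(C)Oc12 | intermediate
6 | (E)-3-(dimethylamino)-1-[7-hydroxy-2,2-dimethyl-5-(triisopropylsilyloxy)chroman-8-yl]prop-2-en-1-one (enaminone, not isolated) | CN(C)/C=C/C(=O)c1c(O)cc(O[Si](C(C)C)(C(C)C)C(C)C)c2CCC(C)(C)Oc12 | intermediate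
7 | 2,2-dimethyl-5-(triisopropylsilyloxy)-3,4-dihydro-2H,10H-pyrano[2,3-f]chromen-10-one (chromone) | O=c1ccoc2cc(O[Si](C(C)C)(C(C)C)C(C)C)c3CCC(C)(C)Oc3c12 | intermediate
8 | 2,2-dimethyl-5-(triisopropylsilyloxy)-3,4,8,9-tetrahydro-2H,10H-pyrano[2,3-f]chromen-10-one (chroman-4-one) | O=C1CCOc2cc(O[Si](C(C)C)(C(C)C)C(C)C)c3CCC(C)(C)Oc3c21 | intermediate
9 | 2-bromo-1-iodo-4-methoxybenzene | COc1ccc(I)c(Br)c1 | starting material
10 | racemic 9-(2-bromo-4-methoxyphenyl)-2,2-dimethyl-5-(triisopropylsilyloxy)-3,4,8,9-tetrahydro-2H,10H-pyrano[2,3-f]chromen-10-one (not isolated) | COc1ccc(C2COc3cc(O[Si](C(C)C)(C(C)C)C(C)C)c4CCC(C)(C)Oc4c3C2=O)c(Br)c1 | intermediate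
11 | 9-methoxy-3-(triisopropylsilyloxy)-6a,11a-didehydropterocarpan with 2,2-dimethyldihydropyran ring E across C1–C2, oxygen on C1 (pterocarpene) | COc1ccc2c(c1)oc1c2COc2cc(O[Si](C(C)C)(C(C)C)C(C)C)c3CCC(C)(C)Oc3c21 | intermediate
12 | (6aS,11aS)-9-methoxy-3-(triisopropylsilyloxy)pterocarpan with 2,2-dimethyldihydropyran ring E across C1–C2, oxygen on C1, cis-fused | COc1ccc2c(c1)O[C@@H]1c3c(cc(O[Si](C(C)C)(C(C)C)C(C)C)c4c3OC(C)(C)CC4)OC[C@H]21 | intermediate
13 | (6aS,11aS)-3-hydroxy-9-methoxypterocarpan with 2,2-dimethyldihydropyran ring E across C1–C2, oxygen on C1, cis-fused (CNP0207547.1) | COc1ccc2c(c1)O[C@@H]1c3c(cc(O)c4c3OC(C)(C)CC4)OC[C@H]21 | target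

## Step count and weak points

Total step count: 8. Longest linear sequence: 8 steps (1 to 13; 9 enters at step 6).

**Step 7 (proposed new method).** The likeliest failure is absence of turnover, because a tetrasubstituted, doubly aryl-conjugated furan bond binds the crowded ruthenium centre poorly. The second is poor facial discrimination, because both alkene substituents lie in the plane of the tetracycle and offer the carbene pocket little to tell apart. The fallback uses known chemistry, sets out from 8 and comes back at 12.
- Chromanone 8 is α-arylated (Pd2(dba)3, XPhos, Cs2CO3, toluene, 90 °C) with 1-bromo-4-methoxy-2-(methoxymethoxy)benzene F1, made from commercial 2-bromo-5-methoxyphenol with MOMCl and iPr2NEt. This gives the racemic 9-[4-methoxy-2-(methoxymethoxy)phenyl] ketone F2.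
- Asymmetric transfer hydrogenation with RuCl(p-cymene)[(S,S)-TsDPEN] in HCO2H/Et3N follows. The α-aryl centre epimerises under the amine, and the catalyst, which by the usual sense for aryl ketones should give the (S) carbinol, reduces one enantiomer faster. Dynamic kinetic resolution should therefore give the cis-(9S,10S) alcohol F3.
- HCl in ethanol at room temperature then removes the MOM group to give the phenol F4 and ionises the doubly ortho- and para-oxygenated benzylic alcohol. The cation is captured by the phenol on the face fixed by the neighbouring centre, closing ring C through O11–C11a to give 12.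

**Step 6 (key step).** The likeliest failure is a C–O closure that lags behind, so that 10 accumulates and is arylated a second time. Base-induced opening of the chromanone at 100 °C and erosion of the iodide/bromide preference, which would scramble the orientation of ring D, are further risks. The fallback sets out from 8 and comes back at 11, forming O11–C11a in place of O11–C10a.
- Ketone 8 is arylated with 1-bromo-4-methoxy-2-(methoxymethoxy)benzene F1 to the MOM-protected aryl ketone F2, exactly as in the fallback to step 7. A monobromide fixes the orientation.
- HCl in MeOH–CH2Cl2 at 40 °C removes the MOM group to give the 2'-hydroxy ketone F5 (racemic 9-(2-hydroxy-4-methoxyphenyl) analogue of 8). Its phenol adds to the carbonyl and the hemiketal dehydrates to the furan, the classical cyclodehydration of 2'-hydroxyisoflavanones, giving 11.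

**Step 2.** The likeliest failure is silylation that is not confined to the para hydroxyl, because the ortho prenyl group slows it while the ortho hydroxyl that is momentarily not chelated competes, giving regioisomers and bis-silyl ether. The fallback sets out from 3 and comes back at 5.
- Triol 3 is cyclised unprotected (p-TsOH, toluene, 60 °C) to 1-(5,7-dihydroxy-2,2-dimethylchroman-8-yl)ethanone F6 and its isomer 1-(5,7-dihydroxy-2,2-dimethylchroman-6-yl)ethanone F7, which are separated by chromatography.
- F6 has one chelated and one free hydroxyl, so TIPSCl and imidazole can only give 5. The selectivity problem is moved from a protection to a separation.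

**Step 3.** The likeliest failure is proton-induced loss or migration of the silyl group, which opens the way to closure on the wrong oxygen, or sluggish closure because the participating hydroxyl is chelated. The fallback sets out from 4 and comes back at 5.
- DDQ in benzene at reflux removes hydride from the benzylic, allylic CH2 of the ortho-prenylphenol. The ortho-quinone methide closes by oxa-6π electrocyclisation to 1-[7-hydroxy-2,2-dimethyl-5-(triisopropylsilyloxy)-2H-chromen-8-yl]ethanone F8.
- Hydrogenation of the chromene double bond (H2, Pd/C, ethyl acetate) gives 5 without any acid.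

**Step 1.** The likeliest failure is O-alkylation and double C-alkylation outrunning the wanted mono-C-prenylation, because every position of the phenolate is nucleophilic. The fallback sets out from 1 and comes back at 3: a Friedel–Crafts prenylation of 1 with 2-methylbut-3-en-2-ol and BF3·OEt2 in dioxane at room temperature, in which the tertiary allyl cation attacks the ring carbon directly and no phenolate is involved.

## Further compounds

F1 | step 7 | 1-bromo-4-methoxy-2-(methoxymethoxy)benzene | COCOc1cc(OC)ccc1Br
F2 | step 7 | racemic 9-[4-methoxy-2-(methoxymethoxy)phenyl]-2,2-dimethyl-5-(triisopropylsilyloxy)-3,4,8,9-tetrahydro-2H,10H-pyrano[2,3-f]chromen-10-one | COCOc1cc(OC)ccc1C1COc2cc(O[Si](C(C)C)(C(C)C)C(C)C)c3CCC(C)(C)Oc3c2C1=O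
F3 | step 7 | (9S,10S)-cis-9-[4-methoxy-2-(methoxymethoxy)phenyl]-2,2-dimethyl-5-(triisopropylsilyloxy)-3,4,9,10-tetrahydro-2H,8H-pyrano[2,3-f]chromen-10-ol | O[C@@H]1c2c(OC[C@@H]1c3ccc(OC)cc3OCOC)cc(O[Si](C(C)C)(C(C)C)C(C)C)c4CCC(C)(C)Oc24
F4 | step 7 | (9S,10S)-cis-9-(2-hydroxy-4-methoxyphenyl)-2,2-dimethyl-5-(triisopropylsilyloxy)-3,4,9,10-tetrahydro-2H,8H-pyrano[2,3-f]chromen-10-ol (not isolated) | O[C@@H]1c2c(OC[C@@H]1c3ccc(OC)cc3O)cc(O[Si](C(C)C)(C(C)C)C(C)C)c4CCC(C)(C)Oc24
F5 | step 6 | racemic 9-(2-hydroxy-4-methoxyphenyl)-2,2-dimethyl-5-(triisopropylsilyloxy)-3,4,8,9-tetrahydro-2H,10H-pyrano[2,3-f]chromen-10-one (not isolated) | COc1ccc(C2COc3cc(O[Si](C(C)C)(C(C)C)C(C)C)c4CCC(C)(C)Oc4c3C2=O)c(O)c1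
F6 | step 2 | 1-(5,7-dihydroxy-2,2-dimethylchroman-8-yl)ethanone | CC(=O)c1c(O)cc(O)c2CCC(C)(C)Oc12
F7 | step 2 | 1-(5,7-dihydroxy-2,2-dimethylchroman-6-yl)ethanone | CC(=O)c1c(O)cc2OC(C)(C)CCc2c1O
F8 | step 3 | 1-[7-hydroxy-2,2-dimethyl-5-(triisopropylsilyloxy)-2H-chromen-8-yl]ethanone | CC(=O)c1c(O)cc(O[Si](C(C)C)(C(C)C)C(C)C)c2C=CC(C)(C)Oc12
F0 | step 1 | none | none
A1 | alternative 1 | (S)-3-[3,5-bis(allyloxy)phenoxy]-2-[4-methoxy-2-(methoxymethoxy)phenyl]propanal | COCOc1cc(OC)ccc1[C@H](C=O)COc1cc(OCC=C)cc(OCC=C)c1
A2 | alternative 1 | (6aS,11aS)-cis-1,3-bis(allyloxy)-9-methoxypterocarpan | COc1ccc2c(c1)O[C@@H]1c3c(OCC=C)cc(OCC=C)cc3OC[C@H]21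
A3 | alternative 2 | 5-(benzyloxy)-2,2-dimethyl-8-(trimethylsilyl)chroman-7-yl trifluoromethanesulfonate | C[Si](C)(C)c1c(OS(=O)(=O)C(F)(F)F)cc(OCc2ccccc2)c2CCC(C)(C)Oc12
A4 | alternative 2 | 2-[2-(benzyloxy)-4-methoxyphenyl]prop-2-enal | C=C(C=O)c1ccc(OC)cc1OCc1ccccc1
A5 | alternative 2 | 3-aryl-2H-chromene (isoflav-3-ene) with rings A, B, D and E, benzyl ethers at O3 and at the ring D oxygen | COc1ccc(C2=Cc3c(cc(OCc4ccccc4)c4CCC(C)(C)Oc34)OC2)c(OCc2ccccc2)c1
A6 | alternative 3 | methyl 2-diazo-2-[4-methoxy-2-({7-(tert-butyldimethylsilyloxy)-2,2-dimethyl-5-(triisopropylsilyloxy)chroman-8-yl}methoxy)phenyl]acetate | COC(=O)C(=[N+]=[N-])c1ccc(OC)cc1OCc1c(O[Si](C)(C)C(C)(C)C)cc(O[Si](C(C)C)(C(C)C)C(C)C)c2CCC(C)(C)Oc12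
A7 | alternative 3 | methyl cis-2-aryl-6-methoxy-2,3-dihydrobenzofuran-3-carboxylate (aryl = 7-(tert-butyldimethylsilyloxy)-2,2-dimethyl-5-(triisopropylsilyloxy)chroman-8-yl) | COc1ccc2c(c1)O[C@H](c1c(O[Si](C)(C)C(C)(C)C)cc(O[Si](C(C)C)(C(C)C)C(C)C)c3CCC(C)(C)Oc13)[C@@H]2C(=O)OC
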